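**Retrosynthetic overview**

1. The methyl ester is traced back to the acid, the primary alcohol and a silyl ether of the 2-(1,2-dioxolan-3-yl)ethanol, so the arm is carried as CH2CH2OSi through the peroxide steps.
2. The dioxolane C5–O1 bond is disconnected to a (3R)-hydroperoxide bearing a C5=CH2 alkene, closed by acid-catalysed Markovnikov cation capture.
3. The C3–OOH bond comes from a 2,2-disubstituted oxetane opened by H2O2 at its tertiary carbon with inversion, and the oxetane comes from a 1,3-diol whose carbinol carbon is that of (R)-mevalonolactone.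
4. The C5–C6 bond comes from the Weinreb amide acetonide of mevalonolactone and the Grignard reagent of [(7R)-8-bromo-7-methyloctyl]benzene (made from (S)-3-bromo-2-methylpropan-1-ol and (5-bromopentyl)benzene); C5=CH2 is installed by Wittig methylenation.
5. The strategy rests on the ring O1–O2–C3–C4–C5 having both peroxide carbons quaternary: C3 (CH3, two-carbon oxygenated arm, C4) is the mevalonolactone carbinol pattern and C5 (CH3, chain, C4) is the tertiary cation of a C5=CH2 alkene. The C3 methyl and the C5 chain are cis (arm and chain trans). Rings form in the order dioxane acetonide (temporary), oxetane (relay), 1,2-dioxolane.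

Key step: step 11

Assumption: (R)-mevalonolactone and (S)-3-bromo-2-methylpropan-1-ol (the Roche-ester-derived C4 unit) are used as commercial single enantiomers.

**Route**

Step 1
Reactants: 1 (5-bromopentyl)benzene; 2 (S)-3-bromo-2-methylpropan-1-ol
Product: 4 (R)-2-methyl-8-phenyloctan-1-ol, via (5-phenylpentyl)magnesium bromide 3 (not isolated)
Conditions: Mg, THF; then 2 (3 used in 2.3 equiv), Li2CuCl4 (5 mol %), THF–NMP, 0 °C → rt; aq. NH4Cl
Reagents that add atoms: none
Why: Copper-catalysed sp3–sp3 cross-coupling of a Grignard reagent with a primary bromide (Kochi type), in which the first equivalent of 3 only turns the hydroxyl into an inert magnesium alkoxide; the stereocentre of 2 is not involved and is carried over (S becomes R only because the CIP ranking of the arms changes).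

Step 2
Reactants: 4 (R)-2-methyl-8-phenyloctan-1-ol
Product: 5 [(7R)-8-bromo-7-methyloctyl]benzene
Conditions: CBr4, PPh3, CH2Cl2, 0 °C → rt
Reagents that add atoms: carbon tetrabromide, BrC(Br)(Br)Br
Why: Appel bromination of a primary alcohol under neutral conditions, which leaves the adjacent stereocentre untouched.

Step 3
Reactants: 6 (R)-mevalonolactone
Product: 7 (3R)-3,5-dihydroxy-N-methoxy-N,3-dimethylpentanamide
Conditions: MeNH(OMe)·HCl, i-PrMgCl, THF, −20 → 0 °C; aq. NH4Cl
Reagents that add atoms: N,O-dimethylhydroxylamine hydrochloride, CNOC.Cl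
Why: Aminolysis of the δ-lactone by the chloromagnesium amide of N,O-dimethylhydroxylamine (Weinreb amide formation), with an extra equivalent of i-PrMgCl covering the tertiary hydroxyl; the carbinol stereocentre is not touched.

Step 4
Reactants: 7 (3R)-3,5-dihydroxy-N-methoxy-N,3-dimethylpentanamide
Product: 8 N-methoxy-N-methyl-2-[(4R)-2,2,4-trimethyl-1,3-dioxan-4-yl]acetamide
Conditions: 2,2-dimethoxypropane, pyridinium p-toluenesulfonate (cat.), CH2Cl2, rt
Reagents that add atoms: 2,2-dimethoxypropane, COC(C)(C)OC
Why: Acid-catalysed transketalisation closes the six-membered acetonide over the 1,3-diol, masking both hydroxyls and blocking relactonisation before the organometallic step.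

Step 5
Reactants: 5 [(7R)-8-bromo-7-methyloctyl]benzene; 8 N-methoxy-N-methyl-2-[(4R)-2,2,4-trimethyl-1,3-dioxan-4-yl]acetamide
Product: 10 (4R)-4-methyl-10-phenyl-1-[(4R)-2,2,4-trimethyl-1,3-dioxan-4-yl]decan-2-one, via [(2R)-2-methyl-8-phenyloctyl]magnesium bromide 9 (not isolated)
Conditions: Mg, THF, 40 °C; then 8, THF, 0 °C → rt; aq. NH4Cl
Reagents that add atoms: none
Why: Grignard addition to a Weinreb amide stops at the chelated tetrahedral adduct and releases the ketone only on work-up, so no tertiary alcohol should form; the methyl-bearing stereocentre ends up β to the carbonyl and cannot epimerise.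

Step 6
Reactants: 10 (4R)-4-methyl-10-phenyl-1-[(4R)-2,2,4-trimethyl-1,3-dioxan-4-yl]decan-2-one
Product: 11 (4S)-2,2,4-trimethyl-4-[(4R)-4-methyl-2-methylidene-10-phenyldecyl]-1,3-dioxane
Conditions: Ph3PCH3Br, KOtBu, THF, 0 °C → rt
Reagents that add atoms: methyltriphenylphosphonium bromide, C[P+](c1ccccc1)(c1ccccc1)c1ccccc1.[Br-]
Why: Wittig methylenation with the non-stabilised ylide, which should add to the ketone faster than it enolises it, so β-elimination of the acetonide oxygen should stay minor (the dioxane descriptor changes to S by CIP ranking only).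

Step 7
Reactants: 11 (4S)-2,2,4-trimethyl-4-[(4R)-4-methyl-2-methylidene-10-phenyldecyl]-1,3-dioxane
Product: 12 (3S,7R)-3,7-dimethyl-5-methylidene-13-phenyltridecane-1,3-diol
Conditions: pyridinium p-toluenesulfonate (cat.), MeOH, rt
Reagents that add atoms: none
Why: Mild acid-catalysed acetal exchange with methanol frees the 1,3-diol, the acid being too weak to protonate the 1,1-disubstituted alkene.

Step 8
Reactants: 12 (3S,7R)-3,7-dimethyl-5-methylidene-13-phenyltridecane-1,3-diol
Product: 14 (2S)-2-methyl-2-[(4R)-4-methyl-2-methylidene-10-phenyldecyl]oxetane, via the primary monotosylate 13 (not isolated)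
Conditions: n-BuLi (1 equiv), THF, 0 °C; TsCl (1 equiv); n-BuLi (1 equiv), 0 → 60 °C
Reagents that add atoms: none
Why: One-pot tosylation of the less hindered primary alkoxide followed by intramolecular Williamson etherification (4-exo-tet) by the tertiary alkoxide; no bond to the carbinol carbon is broken, so its configuration is retained.

Step 9
Reactants: 14 (2S)-2-methyl-2-[(4R)-4-methyl-2-methylidene-10-phenyldecyl]oxetane
Product: 15 (3R,7R)-3-hydroperoxy-3,7-dimethyl-5-methylidene-13-phenyltridecan-1-ol
Conditions: anhydrous H2O2 in Et2O (10 equiv), Me3SiOSO2CF3 (0.3 equiv), Et2O, −78 °C; aq. NaHCO3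
Reagents that add atoms: hydrogen peroxide, OO
Why: Lewis-acid perhydrolysis of a 2,2-disubstituted oxetane, in which H2O2 attacks the tertiary carbon of the activated ring in a strain-releasing, SN2-like opening from the face opposite the departing oxygen, so C3 is inverted and the former ring oxygen becomes the primary hydroxyl.

Step 10
Reactants: 15 (3R,7R)-3-hydroperoxy-3,7-dimethyl-5-methylidene-13-phenyltridecan-1-ol
Product: 16 tert-butyl{[(3R,7R)-3-hydroperoxy-3,7-dimethyl-5-methylidene-13-phenyltridecyl]oxy}diphenylsilane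
Conditions: t-BuPh2SiCl (1.05 equiv), imidazole, CH2Cl2, −20 → 0 °C
Reagents that add atoms: tert-butyl(chloro)diphenylsilane, CC(C)(C)[Si](Cl)(c1ccccc1)c1ccccc1
Why: Silylation with a bulky chlorosilane under weak-base conditions, where the unhindered primary alcohol should react faster than the neutral, less nucleophilic oxygen of the tertiary hydroperoxide; the silyl ether is needed so that the arm oxygen cannot trap the cation as a six-membered ether in the next step.

Step 11
Reactants: 16 tert-butyl{[(3R,7R)-3-hydroperoxy-3,7-dimethyl-5-methylidene-13-phenyltridecyl]oxy}diphenylsilane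
Product: 17 tert-butyl{2-[(3S,5S)-3,5-dimethyl-5-[(2R)-2-methyl-8-phenyloctyl]-1,2-dioxolan-3-yl]ethoxy}diphenylsilane
Conditions: CF3SO3H (10 mol %), CH2Cl2, −40 → 0 °C; Et3N quench; silica chromatography to remove the C5 epimer
Reagents that add atoms: none
Why: Proposed new method: the acid protonates the C5=CH2 alkene at its terminal carbon (Markovnikov), which creates the C5 methyl and a tertiary C5 cation that is captured by the terminal oxygen of the C3 hydroperoxide to form the C5–O1 bond, the proton being released again. The closest known reactions are the intermolecular acid-catalysed addition of tertiary hydroperoxides to 2-methylalkenes (the route to di-tert-alkyl peroxides) and the acid-catalysed hydroalkoxylation of hydroxy alkenes; new here is the ring-closing use on an alkenyl hydroperoxide. The 1,2-dioxolane (O1–O2–C3–C4–C5) closes in a 5-exo sense with respect to the former alkene, and both ring termini are quaternary, which favours closure. C3 is not touched, and the new C5 stereocentre is set by the face of the planar cation that the peroxide oxygen attacks; because C3 and C5 each carry a methyl and a CH2R group of similar size, only a weak substrate bias is expected, so both C5 epimers should form and 17 (C3 methyl cis to the C5 chain, arm and chain trans) is isolated by chromatography. The step needs protonation of the alkene in preference to ionisation of the C3–OOH bond or Hock-type rearrangement, which the catalytic acid, the low temperature and the higher basicity of the 1,1-disubstituted alkene should secure, while the silyl ether keeps the arm oxygen out of the closure.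

Step 12
Reactants: 17 tert-butyl{2-[(3S,5S)-3,5-dimethyl-5-[(2R)-2-methyl-8-phenyloctyl]-1,2-dioxolan-3-yl]ethoxy}diphenylsilane
Product: 18 2-[(3S,5S)-3,5-dimethyl-5-[(2R)-2-methyl-8-phenyloctyl]-1,2-dioxolan-3-yl]ethan-1-ol
Conditions: n-Bu4NF, AcOH, THF, 0 °C → rt
Reagents that add atoms: none
Why: Fluoride-induced cleavage of the silicon–oxygen bond under acetic acid buffering, which the di-tert-alkyl peroxide (no α-hydrogen) should tolerate.

Step 13
Reactants: 18 2-[(3S,5S)-3,5-dimethyl-5-[(2R)-2-methyl-8-phenyloctyl]-1,2-dioxolan-3-yl]ethan-1-ol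
Product: 20 [(3R,5S)-3,5-dimethyl-5-[(2R)-2-methyl-8-phenyloctyl]-1,2-dioxolan-3-yl]acetic acid, via the corresponding aldehyde 19 (not isolated)
Conditions: 2,2,6,6-tetramethylpiperidin-1-oxyl (TEMPO, cat.), PhI(OAc)2 (2.2 equiv), MeCN–H2O, rt
Reagents that add atoms: water, O
Why: Oxoammonium-mediated oxidation of the primary alcohol through the aldehyde hydrate to the carboxylic acid, an oxidant that attacks neither dialkyl peroxides nor the phenyl ring (the C3 descriptor becomes R by CIP ranking only).

Step 14
Reactants: 20 [(3R,5S)-3,5-dimethyl-5-[(2R)-2-methyl-8-phenyloctyl]-1,2-dioxolan-3-yl]acetic acid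
Product: 21 methyl [(3R,5S)-3,5-dimethyl-5-[(2R)-2-methyl-8-phenyloctyl]-1,2-dioxolan-3-yl]acetate (CNP0394871.1)
Conditions: Me3SiCHN2, MeOH–toluene, 0 °C
Reagents that add atoms: (trimethylsilyl)diazomethane, C[Si](C)(C)C=[N+]=[N-]
Why: Esterification of the carboxylic acid with (trimethylsilyl)diazomethane in methanol, a neutral O-methylation that avoids base at the β-peroxy ester.

**Compound list**

1 | (5-bromopentyl)benzene | BrCCCCCc1ccccc1 | starting material
2 | (S)-3-bromo-2-methylpropan-1-ol | OC[C@H](C)CBr | starting material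
3 | (5-phenylpentyl)magnesium bromide | Br[Mg]CCCCCc1ccccc1 | intermediate
4 | (R)-2-methyl-8-phenyloctan-1-ol | OC[C@H](C)CCCCCCc1ccccc1 | intermediate
5 | [(7R)-8-bromo-7-methyloctyl]benzene | BrC[C@H](C)CCCCCCc1ccccc1 | intermediate
6 | (R)-mevalonolactone, (4R)-4-hydroxy-4-methyloxan-2-one | C[C@@]1(O)CCOC(=O)C1 | starting material
7 | (3R)-3,5-dihydroxy-N-methoxy-N,3-dimethylpentanamide | C[C@@](CC(=O)N(C)OC)(O)CCO | intermediate
8 | N-methoxy-N-methyl-2-[(4R)-2,2,4-trimethyl-1,3-dioxan-4-yl]acetamide | C[C@@]1(CC(=O)N(C)OC)OC(C)(C)OCC1 | intermediate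
9 | [(2R)-2-methyl-8-phenyloctyl]magnesium bromide | Br[Mg]C[C@H](C)CCCCCCc1ccccc1 | intermediate
10 | (4R)-4-methyl-10-phenyl-1-[(4R)-2,2,4-trimethyl-1,3-dioxan-4-yl]decan-2-one | C[C@@]1(CC(=O)C[C@H](C)CCCCCCc2ccccc2)OC(C)(C)OCC1 | intermediate
11 | (4S)-2,2,4-trimethyl-4-[(4R)-4-methyl-2-methylidene-10-phenyldecyl]-1,3-dioxane | C[C@@]1(CC(=C)C[C@H](C)CCCCCCc2ccccc2)OC(C)(C)OCC1 | intermediate
12 | (3S,7R)-3,7-dimethyl-5-methylidene-13-phenyltridecane-1,3-diol | C[C@@](CC(=C)C[C@H](C)CCCCCCc1ccccc1)(O)CCO | intermediate
13 | (3S,7R)-3-hydroxy-3,7-dimethyl-5-methylidene-13-phenyltridecyl 4-methylbenzenesulfonate | C[C@@](CC(=C)C[C@H](C)CCCCCCc1ccccc1)(O)CCOS(=O)(=O)c1ccc(C)cc1 | intermediate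
14 | (2S)-2-methyl-2-[(4R)-4-methyl-2-methylidene-10-phenyldecyl]oxetane | C[C@@]1(CC(=C)C[C@H](C)CCCCCCc2ccccc2)OCC1 | intermediate
15 | (3R,7R)-3-hydroperoxy-3,7-dimethyl-5-methylidene-13-phenyltridecan-1-ol | OCC[C@@](OO)(C)CC(=C)C[C@H](C)CCCCCCc1ccccc1 | intermediate
16 | tert-butyl{[(3R,7R)-3-hydroperoxy-3,7-dimethyl-5-methylidene-13-phenyltridecyl]oxy}diphenylsilane | CC(C)(C)[Si](OCC[C@@](OO)(C)CC(=C)C[C@H](C)CCCCCCc1ccccc1)(c1ccccc1)c1ccccc1 | intermediate
17 | tert-butyl{2-[(3S,5S)-3,5-dimethyl-5-[(2R)-2-methyl-8-phenyloctyl]-1,2-dioxolan-3-yl]ethoxy}diphenylsilane | CC(C)(C)[Si](OCC[C@@]1(C)C[C@](C)(C[C@H](C)CCCCCCc2ccccc2)OO1)(c1ccccc1)c1ccccc1 | intermediate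
18 | 2-[(3S,5S)-3,5-dimethyl-5-[(2R)-2-methyl-8-phenyloctyl]-1,2-dioxolan-3-yl]ethan-1-ol | OCC[C@@]1(C)C[C@](C)(C[C@H](C)CCCCCCc2ccccc2)OO1 | intermediate
19 | [(3R,5S)-3,5-dimethyl-5-[(2R)-2-methyl-8-phenyloctyl]-1,2-dioxolan-3-yl]acetaldehyde | O=CC[C@@]1(C)C[C@](C)(C[C@H](C)CCCCCCc2ccccc2)OO1 | intermediate
20 | [(3R,5S)-3,5-dimethyl-5-[(2R)-2-methyl-8-phenyloctyl]-1,2-dioxolan-3-yl]acetic acid | OC(=O)C[C@@]1(C)C[C@](C)(C[C@H](C)CCCCCCc2ccccc2)OO1 | intermediate
21 | methyl [(3R,5S)-3,5-dimethyl-5-[(2R)-2-methyl-8-phenyloctyl]-1,2-dioxolan-3-yl]acetate | COC(=O)C[C@@]1(C)C[C@](C)(C[C@H](C)CCCCCCc2ccccc2)OO1 | target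

**Step count**

Total: 14 steps. Longest linear sequence: 12 steps (steps 3–14 from 6, or steps 1, 2 and 5–14 from 1 and 2).

**Steps most likely to fail**

1. Step 11 (proposed new method). The attack on the planar C5 cation may show poor facial selectivity, so that much material goes to the C5 epimer. The acid may also ionise the C3–OOH bond, which would erode C3 or lose H2O2, or it may only isomerise the alkene. If silica does not resolve the epimers of 17, the separation can be moved to alcohol 18. Fallback, from 16 back to 17: the same C5–O1 bond is made by cycloperoxymercuration, a known closure of alkenyl hydroperoxides. Hg(OAc)2 with a trace of HClO4 in CH2Cl2 at 0 °C should place mercury on the terminal carbon and the hydroperoxide oxygen on C5, giving {[(3S,5S)-5-{2-[tert-butyl(diphenyl)silyl]oxyethyl}-5-methyl-3-[(2R)-2-methyl-8-phenyloctyl]-1,2-dioxolan-3-yl]methyl}mercury acetate F1 together with its epimer at the mercurated ring carbon. Reduction with NaBH4 in aqueous NaOH at 0 °C replaces mercury by hydrogen and returns 17 after removal of the epimer. This avoids strong acid at C3; some fragmentation of the β-peroxyalkyl radical during demercuration has to be accepted.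

2. Step 9. The opening may take on SN1 character and lose part of the inversion at C3, or the neighbouring 1,1-disubstituted alkene may intercept the activated oxetane or be attacked by the acid. Fallback, from 14 back to 18: the peroxide is first placed on C5 and the oxetane is then opened from inside. Isayama–Mukaiyama reductive oxygenation of the alkene of 14 (Co(acac)2 cat., Et3SiH, O2, EtOH, rt) should give triethyl{[(2S,4R)-2,4-dimethyl-1-[(2R)-2-methyloxetan-2-yl]-10-phenyldecan-2-yl]peroxy}silane F2 with its C2 epimer. Buffered n-Bu4NF at 0 °C frees (2R)-2-[(2S,4R)-2-hydroperoxy-2,4-dimethyl-10-phenyldecyl]-2-methyloxetane F3. A Lewis acid (Me3SiOSO2CF3 cat., or Yb(O3SCF3)3) then lets the hydroperoxide open the oxetane at its tertiary carbon, 5-exo and with inversion at C3, giving 18 after separation of the C5 epimer. C3 is still set by inversion of the same oxetane carbon. The ring closure moves to the C3–O2 bond, and steps 10–12 are no longer needed.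

3. Step 10. The hydroperoxide oxygen may be silylated in competition with the primary hydroxyl, giving mixtures of mono- and bis-silylated material. Fallback, from 15 back to 16: both groups are silylated on purpose and the peroxide is then unmasked. Excess t-BuPh2SiCl with imidazole and DMAP in DMF should give tert-butyl{[(3R,7R)-3-{[tert-butyl(diphenyl)silyl]peroxy}-3,7-dimethyl-5-methylidene-13-phenyltridecyl]oxy}diphenylsilane F4. One equivalent of acetic-acid-buffered n-Bu4NF in THF at −20 °C should then cleave only the Si–OO bond, because the hydroperoxide anion is a far better leaving group than a primary alkoxide, and return 16.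

**Further compounds**

F1 | step 11 | {[(3S,5S)-5-{2-[tert-butyl(diphenyl)silyl]oxyethyl}-5-methyl-3-[(2R)-2-methyl-8-phenyloctyl]-1,2-dioxolan-3-yl]methyl}mercury acetate | CC(C)(C)[Si](OCC[C@@]1(C)C[C@](C[Hg]OC(C)=O)(C[C@H](C)CCCCCCc2ccccc2)OO1)(c1ccccc1)c1ccccc1
F2 | step 9 | triethyl{[(2S,4R)-2,4-dimethyl-1-[(2R)-2-methyloxetan-2-yl]-10-phenyldecan-2-yl]peroxy}silane | C[C@@]1(C[C@](C)(C[C@H](C)CCCCCCc2ccccc2)OO[Si](CC)(CC)CC)OCC1
F3 | step 9 | (2R)-2-[(2S,4R)-2-hydroperoxy-2,4-dimethyl-10-phenyldecyl]-2-methyloxetane | C[C@@]1(C[C@](C)(C[C@H](C)CCCCCCc2ccccc2)OO)OCC1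
F4 | step 10 | tert-butyl{[(3R,7R)-3-{[tert-butyl(diphenyl)silyl]peroxy}-3,7-dimethyl-5-methylidene-13-phenyltridecyl]oxy}diphenylsilane | CC(C)(C)[Si](OCC[C@@](OO[Si](c1ccccc1)(c1ccccc1)C(C)(C)C)(C)CC(=C)C[C@H](C)CCCCCCc1ccccc1)(c1ccccc1)c1ccccc1
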